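The dawn run ended, after 30.0 min, with 49.4% of the starting material free and 7.5% as double product, and two of us dispute what the rest is.

| setting | midnight | dawn | delta | zeta |
|---|---|---|---|---|
| starting material | 0.10 M | 0.10 M | 0.10 M | 0.10 M |
| reagent | 0.044 M | 0.26 M | 0.0800 M | 0.400 M |
| scavenger | 0.12 M | 0.12 M | 0.120 M | 0.120 M |
| remark | run made earlier | run made earlier |  |  |
| time |  |  | 1.0 h | 1.0 h |

| run | time / min | double product / % | starting material / % |
|---|---|---|---|
| midnight | 6.00 | 0 | 97.6 |
| midnight | 12.0 | 0.7 | 94.0 |
| midnight | 20.0 | 0.5 | 91.7 |
| midnight | 25.0 | 0.6 | 90.6 |
| midnight | 30.0 | 0.9 | 88.9 |
| dawn | 2.50 | 0 | 93.4 |
| dawn | 8.00 | 0.1 | 80.1 |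
| dawn | 15.0 | 2.4 | 67.9 |
| dawn | 20.0 | 4.0 | 61.1 |
| dawn | 30.0 | 7.5 | 49.4 |

(standard deviation of a reading: 0.5 percentage points)

- the earlier runs were read with a standard deviation of 0.5 percentage points
- a reading of starting material is of its free form alone

- which of these holds the largest part of the starting material at the end of delta (single product / double product / starting material)
- which of these holds the largest part of the starting material at the end of zeta (single product / double product / starting material)
- final double product in zeta, as a percentage of the starting material charged

My colleague counts the rest as single product, 43.1% at that reading. From dawn's last two readings, the rise of double product per loss of starting material, set against the mean ratio of that remainder to starting material, gives a selectivity factor, second step over first, of 0.414. On that view single product piles up.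

I hold otherwise. The reading counts free starting material, so a bound form would pass for conversion, and I trust the double product as the clock instead. I assume equal reactivity of the two sites, with x = k[reagent]t at charged [reagent]. Then starting material, free and bound together, is exp(−x), single product is x·exp(−x), and double product is 1 − (1 + x)·exp(−x). Dawn's double product gives x = 0.450, and so the site constant k, the rate constant per site as read from double product, 9.61 × 10⁻⁴ L mol⁻¹ s⁻¹. On this reckoning 14 percentage points of dawn's starting material is bound at that reading.

Zeta holds 4.00 equivalents of reagent, enough for both sites, so its end state is double product. At its time x = 1.38, which gives 40.3% double against 34.7% single. Delta reaches x = 0.277, so on my reckoning starting material leads there with 75.8%.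

The forecast, on my colleague's side (“Double product follows from the single product”), names starting material for delta, single product for zeta, and 33% double product.

The largest part in delta at its end is starting material, 68.1%. The largest part in zeta at its end is double product, 33.3% against 28.0% single, beside 21.2% free starting material and 17.6% idle adduct.

    scavenger + released group → scavenged by-product (k = 0.00400 L mol⁻¹ s⁻¹)
    released group → by-product carried off (k = 6.40 × 10⁻⁵ s⁻¹)
    reagent + single product → double product + released group (k = 0.00110 L mol⁻¹ s⁻¹)
    reagent → decomposition product (k = 1.00 × 10⁻⁷ s⁻¹)
    starting material + released group ⇌ idle adduct, settled at all times (K = 22.0 L mol⁻¹)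
    starting material + reagent → single product + released group (k = 0.00110 L mol⁻¹ s⁻¹)

My double product for zeta lies 7 points above the flask's. Read at 15 min, zeta has x = 0.346, giving 4.77% double against the simulated 5.17%. There single product, at 23.1%, leads double, as it does in delta: that is my colleague's region. Zeta has not come to rest: at 10.0 h it holds 99.1% double product and 0.604% single, with 50.1% of its reagent and 1.56% of its scavenger left.

The runs are simulated with constants of no real substance; the scatter is artificial.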